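The readings were computed with constants of no real substance; the scatter is artificial.

The reading was due at 80 min, in two flasks, noon and summer, that differ in the partner charged.

| flask | substrate | partner | free catalyst | second catalyst | remark | time |
|---|---|---|---|---|---|---|
| Thursday's | 0.020 M | 0.036 M | 100 µM | 100 µM | run made earlier |  |
| Friday's | 0.020 M | 0.079 M | 100 µM | 100 µM | run made earlier |  |
| noon | 0.020 M | 0.0220 M | 100 µM | 100 µM |  | 80 min |
| summer | 0.020 M | 0.0660 M | 100 µM | 100 µM |  | 80 min |

| run | time / min | substrate / % | product / % | open intermediate / % |
|---|---|---|---|---|
| Thursday's | 3.00 | 96 | 1 | 0 |
| Thursday's | 8.00 | 88 | 0 | 11 |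
| Thursday's | 15.0 | 80 | 7 | 18 |
| Thursday's | 40.0 | 58 | 16 | 29 |
| Friday's | 5.00 | 89 | 0 | 8 |
| Friday's | 15.0 | 82 | 2 | 16 |
| Friday's | 25.0 | 68 | 12 | 20 |
| Friday's | 40.0 | 57 | 22 | 29 |

(standard deviation of a reading: 2 percentage points)

- which of these there is most of at the end, counted by the substrate in it, noon (product / open intermediate / substrate)
- which of these there is most of at the end, counted by the substrate in it, summer (product / open intermediate / substrate)
- amount of the one of these that there is most of at the end, in percent of the substrate charged, noon
- amount of the one of these that there is most of at the end, in percent of the substrate charged, summer

- the numbers in the tables scatter with a standard deviation of 2 percentage points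
- what may be going on: substrate + free catalyst -> free catalyst + open intermediate; second catalyst + open intermediate <-> catalyst intermediate; partner + catalyst intermediate -> second catalyst + product; partner -> decomposed reagent

I began with the substrate, because it did not answer to partner: at 40.0 min Thursday's run held 58 % and Friday's 57 %, though Friday's had 2.19 times the [partner]. So I treated its loss as pseudo-first-order and read from Thursday's last reading the substrate half-life, 50.9 min, the time in which the substrate standing is halved. By 80 min that leaves 33.6 % in noon and in summer, so 66.4 % is converted. The second catalyst charge is 0.500 % of the substrate's, so I counted the balance in substrate, open intermediate and product.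

Two extremes can be solved at once. If partner did nothing, the whole 66.4 % would stand as open intermediate; if open intermediate were passed on instantly, it would become product for as long as partner lasted, up to the whole 66.4 %. The real flasks lie between, and the readings place them. Product's share of product plus open intermediate at the last reading was 35.6 % on Thursday and 43.1 % on Friday.

Noon has less partner than Thursday's run but is read later, so I kept Thursday's share, which gave about 42.8 % open intermediate there. For product to lead in summer, its share had to pass 50.7 %. Friday's share had climbed from 37.5 % at 25.0 min, so I put product first in summer.

The forecast gave noon open intermediate at 37 %, calling it “a close call”, which is lower than my figure, and summer product at 43 %.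

Noon gave open intermediate at 44.6 % and summer product at 40.0 %.

    substrate + free catalyst → free catalyst + open intermediate (k = 150 L mol⁻¹ min⁻¹)
    second catalyst + open intermediate ⇌ catalyst intermediate (K = 26.0 L mol⁻¹, k = 350 L mol⁻¹ min⁻¹)
    partner + catalyst intermediate → second catalyst + product (k = 1400 L mol⁻¹ min⁻¹)
    partner → decomposed reagent (k = 0.0230 min⁻¹)

In summer at 21.6 min, partner's half-life by decomposition was 30 min, shorter than the 46 min of substrate by its own step, and decomposition used partner 8.0 times as fast as the product step did. At 80 min, summer still held 30 % of its substrate but 10 % of its partner. Left until 3.0 h, which is 3.54 of the substrate half-lives I had read, the same flask held 6.72 % substrate, 53.3 % product and 39.9 % open intermediate, with 0.15 % of its partner remaining.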